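(Readings and results are calculated for substances that don't exist; scatter was added.)

The constants I wanted were those of two competing losses of the starting material, and the three runs gave their ratio without either constant.

common to all: starting material 0.42 M
- south-west: reagent 2 equiv; second substrate 2 equiv; run made earlier
- south-east: reagent 4.5 equiv; second substrate 2 equiv; run made earlier
- north-east: reagent 3 equiv; second substrate 1 equiv; run made earlier
- flask: reagent 3.00 equiv; second substrate 2.00 equiv; time 15 min

| run | time / min | target / % | starting material / % |
|---|---|---|---|
| south-west | 4.00 | 12.2 | 50.2 |
| south-west | 5.00 | 16.9 | 42.6 |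
| south-west | 6.00 | 18.4 | 36.6 |
| south-west | 8.00 | 20.1 | 28.1 |
| south-west | 10.0 | 24.3 | 21.5 |
| south-east | 4.00 | 29.0 | 38.9 |
| south-east | 5.00 | 32.4 | 29.6 |
| south-east | 6.00 | 34.4 | 24.8 |
| south-east | 8.00 | 39.9 | 16.3 |
| south-east | 10.0 | 41.8 | 12.0 |
| north-east | 4.00 | 23.0 | 59.8 |
| north-east | 5.00 | 27.8 | 50.6 |
| north-east | 6.00 | 27.7 | 44.5 |
| north-east | 8.00 | 34.7 | 35.5 |
| north-east | 10.0 | 40.3 | 30.1 |

(each reading ± 1 percentage point)

- time up to 15 min at which target stands highest
- the amount of target, in percent of the starting material charged, at that time

- the numbers in the tables scatter by 1 percentage point (one standard deviation)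

At the last reading of each run I divided the target by the starting material lost any other way, then divided that by the charged ratio c(reagent)/c(second substrate). This gave 0.448 in the south-west run, 0.402 in the south-east run and 0.454 in the north-east run, and I read their mean as the selectivity factor g, 0.435. Target rose from first to last reading in each run, so I put the highest value in the flask at 15 min.

For the lower end of my bracket I took the lowest factor and the south-west first-order fall of starting material carried on to 15 min, which reckons to 10.6% left, since that run had less reagent. For the upper end I took the highest factor and the south-east first-order fall, which reckons to 4.50% left, since that run had more reagent. My bracket for the flask ran from 33.6% to 38.7%.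

The forecast gave 37% at 15 min, choosing that time on the ground that “Target is still rising slowly”, and its amount stands inside that bracket.

The flask gave 34.7% at 15.0 min, inside the bracket.

    starting material + reagent → target (k = 0.00100 M⁻¹ s⁻¹)
    second substrate + reagent → second product (k = 4.00 × 10⁻⁵ M⁻¹ s⁻¹)
    starting material + second substrate → cross product (k = 0.00270 M⁻¹ s⁻¹)
    starting material ⇌ dormant form (K = 0.840, k = 7.50 × 10⁻⁵ s⁻¹)
    target → over-reaction product (k = 2.40 × 10⁻⁷ s⁻¹)

In the flask the conversion into cross product used starting material 1.6 times as fast as the conversion into target at 3.00 min and 1.4 times as fast at 15.0 min, and g, applied to the loss that left 6.9% of the starting material, reckons to 36.8% of target, where the flask held 34.7% beside cross product at 56.3%. With 5.00 equiv of second substrate, g gives the neighbouring flask a target share of 20.7% of the starting material lost, and that flask held 18.6% of target with 0.45% of its starting material left.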